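**Plan**

Dienone ring numbering: C1 (C=O), C2 (CH2–benzofuranyl), C3 (H), C4 (OMe and Z-cinnamyl, the only stereocentre, R), C5 (OMe), C6 (H).
Retrosynthetic cuts, in order: ArO–Si; the Z C=C back to C≡C; the C(sp)–phenyl bond; then, with cyclopentadiene re-added across C2=C3, the O–CH3 and C4–CH2 bonds, which leads to the C4 ketone of a 2-methoxy-5-alkyl-1,4-benzoquinone; last, the quinone-ring–CH2 bond and the furan C3–C3a and O–CH2 bonds.
Enabling feature: C2=C3 carries only an alkyl group, so it is the one dienophilic alkene of that quinone (C5=C6 is switched off by its methoxy group). It lies next to the C4 carbonyl whose faces must be distinguished, so a norbornene ring built on C2 and C3 covers one face of C4.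
Forward order: furan ring (aryloxy ketone cyclodehydration), CH2 link to the future quinone ring (Friedel–Crafts), oxidation to the quinone, norbornene ring (Diels–Alder), C4–propargyl bond, O-methylation, loss of cyclopentadiene, phenyl onto the alkyne, semihydrogenation, desilylation.
Stereochemistry: a chiral oxazaborolidinium catalyst selects the quinone face (four temporary centres), the folded endo adduct relays this to C4 through convex-face attack, and the cycloreversion erases the temporary centres. The Z alkene comes from syn hydrogenation.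

Key step: step 8

Assumption: the sense of induction is taken from the α-C–H···O binding model of this catalyst family, which calls for the catalyst built from (R)-α,α-diphenylprolinol. If the adduct proves antipodal, the catalyst from the (S)-amino alcohol is used and nothing else changes.
Abbreviation in names: Bf = 6-methoxy-3-phenyl-5-(triisopropylsilyloxy)-1-benzofuran-2-yl.

**Route**

Step 1
Reactants: 1 4-(benzyloxy)-3-methoxyphenol; 2 phenacyl bromide (2-bromo-1-phenylethan-1-one)
Product: 3 2-[4-(benzyloxy)-3-methoxyphenoxy]-1-phenylethan-1-one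
Conditions: K2CO3, acetone, reflux
Reagents that add atoms: none
Why: Williamson ether synthesis, in which the phenoxide displaces the activated primary α-bromide by SN2 and no other nucleophilic site is free.

Step 2
Reactants: 3 2-[4-(benzyloxy)-3-methoxyphenoxy]-1-phenylethan-1-one
Product: 4 5-(benzyloxy)-6-methoxy-3-phenyl-1-benzofuran
Conditions: TsOH·H2O (0.2 equiv), PhMe, reflux, Dean–Stark
Reagents that add atoms: none
Why: Acid-catalysed cyclodehydration of an α-aryloxy ketone (intramolecular Friedel–Crafts hydroxyalkylation, then loss of water) should close the furan ring at the carbon para to the methoxy group, since the other ortho position is squeezed between two oxygens, while a catalytic sulfonic acid should spare the benzyl ether and avoid the 3-aryl to 2-aryl shift known for hot polyphosphoric acid.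

Step 3
Reactants: 4 5-(benzyloxy)-6-methoxy-3-phenyl-1-benzofuran
Product: 5 6-methoxy-3-phenyl-1-benzofuran-5-ol
Conditions: H2 (1 atm), Pd/C (10 wt %), EtOAc–EtOH, rt, stopped after one equivalent of H2
Reagents that add atoms: none
Why: Catalytic hydrogenolysis of a benzyl aryl ether is much faster at 1 atm than saturation of the aromatic furan C2=C3 bond.

Step 4
Reactants: 5 6-methoxy-3-phenyl-1-benzofuran-5-ol
Product: 6 6-methoxy-3-phenyl-5-(triisopropylsilyloxy)-1-benzofuran
Conditions: TIPSCl, imidazole, DMF, rt
Reagents that add atoms: chlorotriisopropylsilane, CC(C)[Si](Cl)(C(C)C)C(C)C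
Why: Imidazole-promoted silylation of a phenol, with the bulky triisopropylsilyl group chosen because the aryl silyl ether must outlast n-BuLi, Lewis and Brønsted acids, NaH and 180 °C and still leave with fluoride at the end.

Step 5
Reactants: 6 6-methoxy-3-phenyl-5-(triisopropylsilyloxy)-1-benzofuran
Product: 8 Bf-methanol, via 2-lithiobenzofuran 7 (not isolated)
Conditions: n-BuLi, THF, −78 °C; then (CH2O)n, −78 °C → rt; aq NH4Cl
Reagents that add atoms: formaldehyde (as paraformaldehyde), C=O
Why: Heteroatom-assisted lithiation followed by hydroxymethylation, relying on benzofuran C2–H (α to the ring oxygen) being kinetically far more acidic at −78 °C than the arene C7–H between two oxygens.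

Step 6
Reactants: 8 Bf-methanol; 9 3,4-dimethoxyphenol
Product: 10 4,5-dimethoxy-2-(Bf-methyl)phenol
Conditions: 9 (3 equiv), Bi(OTf)3 (5 mol %), CH2Cl2, 0 °C → rt
Reagents that add atoms: none
Why: Friedel–Crafts benzylation with a π-activated alcohol, in which the benzofuran-2-ylmethyl cation is captured by the excess phenol at its C6, the most nucleophilic and least hindered position (ortho to OH, para to the 3-methoxy group).

Step 7
Reactants: 10 4,5-dimethoxy-2-(Bf-methyl)phenol
Product: 11 2-methoxy-5-(Bf-methyl)cyclohexa-2,5-diene-1,4-dione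
Conditions: PhI(OAc)2 (1.1 equiv), MeCN–H2O (4:1), 0 °C
Reagents that add atoms: water, O
Why: Hypervalent-iodine oxidative demethylation of a p-methoxyphenol, in which only the free phenol can bind to iodine, water adds at the para carbon bearing methoxy, and the hemiketal loses methanol to give the p-quinone while the silylated benzofuran stays untouched.

Step 8
Reactants: 11 2-methoxy-5-(Bf-methyl)cyclohexa-2,5-diene-1,4-dione; 12 cyclopenta-1,3-diene (freshly cracked from dicyclopentadiene)
Product: 13 endo adduct (1S,4R,4aS,8aR)-7-methoxy-4a-(Bf-methyl)-1,4,4a,8a-tetrahydro-1,4-methanonaphthalene-5,8-dione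
Conditions: 12 (5 equiv), (3aR)-3,3-diphenyl-1-(2-methylphenyl)tetrahydro-1H,3H-pyrrolo[1,2-c][1,3,2]oxazaborole (20 mol %) protonated with HN(SO2CF3)2 (18 mol %), CH2Cl2, −78 → −40 °C
Reagents that add atoms: none
Why: The quinone, activated by coordination of the boron cation to a carbonyl oxygen, and cyclopentadiene combine in a concerted, asynchronous, suprafacial [4+2] cycloaddition; the closest known reaction type is the oxazaborolidinium-catalysed Diels–Alder reaction of 2,5-dialkyl-1,4-benzoquinones with cyclopentadiene. The one ring that closes is the cyclohexene of the norbornene (C2, C3 and four diene carbons), formed intermolecularly by bonding of C2 and C3 to the two diene termini in one step, with the diene CH2 left as the one-carbon bridge. Site selectivity is secured by the substrate: the C5 methoxy group turns C5=C6 into a vinylogous ester alkene of high LUMO, so only the alkyl-substituted C2=C3 bond is dienophilic. The productive complex should be the one at the C4 oxygen, on the lone pair beside C3–H (C3–H···O contact to the catalyst oxygen), because the more basic C1 oxygen gives a donor-stabilised, unreactive complex and has its lone pair beside C2 blocked by the arylmethyl group; in this complex C2=C3 lies over a catalyst phenyl ring and only one quinone face is open, and binding at O1 beside C6–H would leave the same face open. That face choice sets C2 and C3 (cis by suprafacial addition), and the endo rule, with both carbonyls under the diene and H and the arylmethyl group towards the CH2 bridge, sets the two bridgeheads relative to them, so all four centres (1S,4R,4aS,8aR) stem from one catalyst-controlled event. The low temperature keeps the uncatalysed racemic reaction negligible, and the quaternary C2 rules out later aromatisation of the adduct by enolisation.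

Step 9
Reactants: 13 endo adduct; 14 propargyl bromide (3-bromoprop-1-yne)
Product: 16 (1S,4R,4aS,8R,8aR)-8-hydroxy-7-methoxy-4a-(Bf-methyl)-8-(prop-2-yn-1-yl)-4,4a,8,8a-tetrahydro-1,4-methanonaphthalen-5(1H)-one, via allenylzinc bromide 15 (not isolated)
Conditions: 14, Zn dust, THF, 0 °C, solution filtered from excess Zn (which could reduce the enedione); then 13, THF, −78 → −20 °C; aq NH4Cl
Reagents that add atoms: none
Why: Barbier-type propargylation with a preformed allenylzinc reagent, which adds through a cyclic SE2' transition state and therefore gives the homopropargyl and not the allenyl carbinol; it should choose the C4 ketone (C1 is a vinylogous ester carbonyl next to the quaternary C2) and reach it only from the convex face, the side of C3–H, because the concave face lies under the norbornene C=C, so that C4 is set as R with its hydroxyl endo.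

Step 10
Reactants: 16 tertiary carbinol
Product: 17 (1S,4R,4aS,8R,8aR)-7,8-dimethoxy-4a-(Bf-methyl)-8-(prop-2-yn-1-yl)-4,4a,8,8a-tetrahydro-1,4-methanonaphthalen-5(1H)-one
Conditions: NaH (1.5 equiv) added to 16 and MeI (10 equiv), THF, 0 °C → rt
Reagents that add atoms: iodomethane, CI
Why: Williamson O-methylation of a substrate with no enolisable C–H (C2 is quaternary and C3–H is no longer α to a carbonyl), run with a sodium counter-ion and MeI present from the start so that the alkoxide is trapped before an anionic oxy-Cope shift of its 1,5-enyne unit or attack on the aryl silyl ether can compete, and leaving the configuration at C4 untouched.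

Step 11
Reactants: 17 methyl ether adduct
Product: 18 (4R)-4,5-dimethoxy-2-(Bf-methyl)-4-(prop-2-yn-1-yl)cyclohexa-2,5-dien-1-one
Conditions: o-dichlorobenzene (0.01 M), 180 °C, N2 sweep
Reagents that add atoms: none
Why: Thermal retro-Diels–Alder reaction, driven by relief of strain around the quaternary ring-fusion carbon and the crowded endo ether, by the gain of a cross-conjugated dienone and by loss of volatile cyclopentadiene, which deletes the four temporary centres while C4, outside the pericyclic array, keeps its R configuration.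

Step 12
Reactants: 18 terminal alkyne dienone; 19 iodobenzene
Product: 20 (4R)-4,5-dimethoxy-2-(Bf-methyl)-4-(3-phenylprop-2-yn-1-yl)cyclohexa-2,5-dien-1-one
Conditions: PdCl2(PPh3)2 (3 mol %), CuI (5 mol %), Et3N, THF, rt
Reagents that add atoms: none
Why: Sonogashira coupling, placed after the cycloreversion because the strained norbornene alkene would intercept the arylpalladium iodide intermediate by carbopalladation, and run with a tertiary amine that cannot displace the vinylogous ester methoxy group.

Step 13
Reactants: 20 aryl alkyne dienone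
Product: 21 (4R)-4,5-dimethoxy-2-(Bf-methyl)-4-[(2Z)-3-phenylprop-2-en-1-yl]cyclohexa-2,5-dien-1-one
Conditions: H2 (1 atm), Pd/CaCO3 poisoned with Pb(OAc)2, quinoline, EtOAc, rt, stopped after one equivalent of H2
Reagents that add atoms: none
Why: Lindlar semihydrogenation, in which syn delivery of H2 to the adsorbed alkyne gives the Z alkene and the poisoned surface should leave the trisubstituted ring alkenes and the quinol ether alone.

Step 14
Reactants: 21 silyl-protected Z alkene
Product: 22 target (4R)-2-[(5-hydroxy-6-methoxy-3-phenyl-1-benzofuran-2-yl)methyl]-4,5-dimethoxy-4-[(2Z)-3-phenylprop-2-en-1-yl]cyclohexa-2,5-dien-1-one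
Conditions: Bu4NF, AcOH (1:1), THF, 0 °C
Reagents that add atoms: none
Why: Fluoride-induced cleavage of an aryl silyl ether, buffered with acetic acid so that the phenoxide is protonated at once and neither the dienone nor the Z alkene meets a strong base.

**Compound list**

1 | 4-(benzyloxy)-3-methoxyphenol | COc1cc(O)ccc1OCc1ccccc1 | starting material
2 | phenacyl bromide | O=C(CBr)c1ccccc1 | starting material
3 | 2-[4-(benzyloxy)-3-methoxyphenoxy]-1-phenylethan-1-one | COc1cc(OCC(=O)c2ccccc2)ccc1OCc1ccccc1 | intermediate
4 | 5-(benzyloxy)-6-methoxy-3-phenyl-1-benzofuran | COc1cc2occ(-c3ccccc3)c2cc1OCc1ccccc1 | intermediate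
5 | 6-methoxy-3-phenyl-1-benzofuran-5-ol | COc1cc2occ(-c3ccccc3)c2cc1O | intermediate
6 | 6-methoxy-3-phenyl-5-(triisopropylsilyloxy)-1-benzofuran | COc1cc2occ(-c3ccccc3)c2cc1O[Si](C(C)C)(C(C)C)C(C)C | intermediate
7 | 2-lithio derivative of 6 (not isolated) | COc1cc2oc([Li])c(-c3ccccc3)c2cc1O[Si](C(C)C)(C(C)C)C(C)C | intermediate
8 | [6-methoxy-3-phenyl-5-(triisopropylsilyloxy)-1-benzofuran-2-yl]methanol | COc1cc2oc(CO)c(-c3ccccc3)c2cc1O[Si](C(C)C)(C(C)C)C(C)C | intermediate
9 | 3,4-dimethoxyphenol | COc1ccc(O)cc1OC | starting material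
10 | 4,5-dimethoxy-2-(Bf-methyl)phenol | COc1cc(O)c(Cc2oc3cc(OC)c(O[Si](C(C)C)(C(C)C)C(C)C)cc3c2-c2ccccc2)cc1OC | intermediate
11 | 2-methoxy-5-(Bf-methyl)cyclohexa-2,5-diene-1,4-dione | COC1=CC(=O)C(Cc2oc3cc(OC)c(O[Si](C(C)C)(C(C)C)C(C)C)cc3c2-c2ccccc2)=CC1=O | intermediate
12 | cyclopenta-1,3-diene | C1=CCC=C1 | starting material
13 | (1S,4R,4aS,8aR)-7-methoxy-4a-(Bf-methyl)-1,4,4a,8a-tetrahydro-1,4-methanonaphthalene-5,8-dione (endo) | COC1=CC(=O)[C@@]2(Cc4oc5cc(OC)c(O[Si](C(C)C)(C(C)C)C(C)C)cc5c4-c4ccccc4)[C@H]3C=C[C@H](C3)[C@H]2C1=O | intermediate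
14 | propargyl bromide | C#CCBr | starting material
15 | allenylzinc bromide (not isolated) | C=C=C[Zn]Br | intermediate
16 | (1S,4R,4aS,8R,8aR)-8-hydroxy-7-methoxy-4a-(Bf-methyl)-8-(prop-2-yn-1-yl)-4,4a,8,8a-tetrahydro-1,4-methanonaphthalen-5(1H)-one | COC1=CC(=O)[C@@]2(Cc4oc5cc(OC)c(O[Si](C(C)C)(C(C)C)C(C)C)cc5c4-c4ccccc4)[C@H]3C=C[C@H](C3)[C@H]2[C@]1(O)CC#C | intermediate
17 | (1S,4R,4aS,8R,8aR)-7,8-dimethoxy-4a-(Bf-methyl)-8-(prop-2-yn-1-yl)-4,4a,8,8a-tetrahydro-1,4-methanonaphthalen-5(1H)-one | COC1=CC(=O)[C@@]2(Cc4oc5cc(OC)c(O[Si](C(C)C)(C(C)C)C(C)C)cc5c4-c4ccccc4)[C@H]3C=C[C@H](C3)[C@H]2[C@]1(OC)CC#C | intermediate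
18 | (4R)-4,5-dimethoxy-2-(Bf-methyl)-4-(prop-2-yn-1-yl)cyclohexa-2,5-dien-1-one | COC1=CC(=O)C(Cc2oc3cc(OC)c(O[Si](C(C)C)(C(C)C)C(C)C)cc3c2-c2ccccc2)=C[C@@]1(CC#C)OC | intermediate
19 | iodobenzene | Ic1ccccc1 | starting material
20 | (4R)-4,5-dimethoxy-2-(Bf-methyl)-4-(3-phenylprop-2-yn-1-yl)cyclohexa-2,5-dien-1-one | COC1=CC(=O)C(Cc2oc3cc(OC)c(O[Si](C(C)C)(C(C)C)C(C)C)cc3c2-c2ccccc2)=C[C@@]1(CC#Cc1ccccc1)OC | intermediate
21 | (4R)-4,5-dimethoxy-2-(Bf-methyl)-4-[(2Z)-3-phenylprop-2-en-1-yl]cyclohexa-2,5-dien-1-one | COC1=CC(=O)C(Cc2oc3cc(OC)c(O[Si](C(C)C)(C(C)C)C(C)C)cc3c2-c2ccccc2)=C[C@@]1(C/C=C\c1ccccc1)OC | intermediate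
22 | (4R)-2-[(5-hydroxy-6-methoxy-3-phenyl-1-benzofuran-2-yl)methyl]-4,5-dimethoxy-4-[(2Z)-3-phenylprop-2-en-1-yl]cyclohexa-2,5-dien-1-one | COC1=CC(=O)C(Cc2oc3cc(OC)c(O)cc3c2-c2ccccc2)=C[C@@]1(C/C=C\c1ccccc1)OC | target

**Step count and risks**

Total step count: 14. Longest linear sequence: 14 steps, from 1 to 22. Compounds 2, 9, 12, 14 and 19 are bought.

Step 8. Facial discrimination may be poor or reversed, because the catalyst can bind to two carbonyl oxygens and several ether oxygens and a bulky arylmethyl group sits on the reacting bond. Turnover may also be so slow that the warming it requires lets the racemic background reaction take over. The fallback sets out from 11 and 12. The cycloaddition is run without catalyst (CH2Cl2, rt), which should give the endo adduct as a racemate, that is 13 together with the antipodal endo adduct F1. The two are separated by preparative supercritical-fluid chromatography on an amylose tris(3,5-dimethylphenylcarbamate) phase. Compound 13 re-enters the route at step 9, and F1 is heated in o-dichlorobenzene so that it reverts to 11 and 12 for another pass.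

Step 11. The cycloreversion may need a temperature at which the liberated dienone undergoes a [3,3] shift of the propargyl group from C4 to C6 followed by aromatisation. The fallback sets out from 13 and caps the alkyne terminus, which is the carbon that would have to bond to C6. 3-Bromo-1-(trimethylsilyl)prop-1-yne and Zn give the silylated allenylzinc bromide F2. This adds to 13 as in step 9 to give the silyl-capped carbinol F3. NaH and MeI convert F3 into the silyl-capped methyl ether F4. Thermolysis in o-dichlorobenzene then releases the silyl-capped dienone F5, in which the bulky terminus should slow the sigmatropic shift. K2CO3 in MeOH at 0 °C removes the alkynyl silane only, and the route is rejoined at 18.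

Step 10. Etherification of the tertiary alkoxide buried in the concave pocket may be slow, which would let the anionic oxy-Cope shift or silyl transfer from the aryl ether compete. The fallback sets out from 16 and reverses the order of events. The free carbinol is thermolysed first (o-dichlorobenzene, 180 °C) to give the (R)-quinol F6, whose hydroxyl is no longer shielded by the bicycle. F6 is then methylated without base strength, using MeOTf and 2,6-di-tert-butyl-4-methylpyridine in CH2Cl2, which rejoins the route at 18.

**Further compounds**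

F1 | step 8 | (1R,4S,4aR,8aS)-7-methoxy-4a-(Bf-methyl)-1,4,4a,8a-tetrahydro-1,4-methanonaphthalene-5,8-dione (antipode of 13) | COC1=CC(=O)[C@]2(Cc4oc5cc(OC)c(O[Si](C(C)C)(C(C)C)C(C)C)cc5c4-c4ccccc4)[C@@H]3C=C[C@@H](C3)[C@@H]2C1=O
F2 | step 11 | [1-(trimethylsilyl)propa-1,2-dien-1-yl]zinc bromide | C=C=C([Zn]Br)[Si](C)(C)C
F3 | step 11 | (1S,4R,4aS,8R,8aR)-8-hydroxy-7-methoxy-4a-(Bf-methyl)-8-[3-(trimethylsilyl)prop-2-yn-1-yl]-4,4a,8,8a-tetrahydro-1,4-methanonaphthalen-5(1H)-one | COC1=CC(=O)[C@@]2(Cc4oc5cc(OC)c(O[Si](C(C)C)(C(C)C)C(C)C)cc5c4-c4ccccc4)[C@H]3C=C[C@H](C3)[C@H]2[C@]1(O)CC#C[Si](C)(C)C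
F4 | step 11 | (1S,4R,4aS,8R,8aR)-7,8-dimethoxy-4a-(Bf-methyl)-8-[3-(trimethylsilyl)prop-2-yn-1-yl]-4,4a,8,8a-tetrahydro-1,4-methanonaphthalen-5(1H)-one | COC1=CC(=O)[C@@]2(Cc4oc5cc(OC)c(O[Si](C(C)C)(C(C)C)C(C)C)cc5c4-c4ccccc4)[C@H]3C=C[C@H](C3)[C@H]2[C@]1(OC)CC#C[Si](C)(C)C
F5 | step 11 | (4R)-4,5-dimethoxy-2-(Bf-methyl)-4-[3-(trimethylsilyl)prop-2-yn-1-yl]cyclohexa-2,5-dien-1-one | COC1=CC(=O)C(Cc2oc3cc(OC)c(O[Si](C(C)C)(C(C)C)C(C)C)cc3c2-c2ccccc2)=C[C@@]1(CC#C[Si](C)(C)C)OC
F6 | step 10 | (4R)-4-hydroxy-5-methoxy-2-(Bf-methyl)-4-(prop-2-yn-1-yl)cyclohexa-2,5-dien-1-one | COC1=CC(=O)C(Cc2oc3cc(OC)c(O[Si](C(C)C)(C(C)C)C(C)C)cc3c2-c2ccccc2)=C[C@@]1(CC#C)O
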